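**Strategy.** Everything rests on opening ring D, the 2,2-dimethylpyran fused to ring B (primed locants, C1' on C2) through O4' and C5', with C5' para to the 2'-oxygen: this O4'–CMe2–CH=CH–C5' unit is the retron of an aryl 1,1-dimethylpropargyl ether. Heating the (2S)-flavanone that carries this ether on O4' moves the propargyl carbon chain to C5' and recloses O4'–CMe2, so ring D forms in one neutral operation that leaves C2 alone. The precursor is the 8-prenylflavanone with O5, O7 and O2' as triisopropylsilyl ethers; its propargyl ether is made before C2 exists, so the flavanone is never alkylated under base, and a single buffered fluoride step finishes the synthesis.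

Key step: step 10

Assumption: the rhodium/(S,S)-Ph-bod* catalyst is taken to attack the chromone with the facial sense it shows toward 2-cyclohexenone, which means aryl delivery to the Re face of C2 and the 2S product; if the sense proved opposite, the (R,R)-diene would be used.

**Route**

Step 1
Reactants: 1 2,4,6-trihydroxyacetophenone; 2 1-bromo-3-methylbut-2-ene
Product: 3 1-[2,4,6-trihydroxy-3-(3-methylbut-2-enyl)phenyl]ethanone
Conditions: DBU, THF, 0 °C to rt (1 in excess)
Reagents that add atoms: none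
Why: C-alkylation of a phloroglucinol-type phenoxide (C-prenylation), in which DBU generates the ambident phenoxide of 1, one of its two equivalent nucleophilic ring carbons attacks the primary carbon of the allylic bromide, and the excess of 1 holds back double prenylation.

Step 2
Reactants: 3 1-[2,4,6-trihydroxy-3-(3-methylbut-2-enyl)phenyl]ethanone
Product: 4 1-[2-hydroxy-3-(3-methylbut-2-enyl)-4,6-bis(triisopropylsilyloxy)phenyl]ethanone
Conditions: i-Pr3SiCl (2.3 equiv), imidazole, DMF, rt to 40 °C
Reagents that add atoms: chlorotri(propan-2-yl)silane, CC(C)[Si](Cl)(C(C)C)C(C)C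
Why: Silyl ether formation under steric control, in which the bulky chlorosilane should take the 4-hydroxyl and the ortho-hydroxyl next to the ring hydrogen while the hydroxyl wedged between acetyl and prenyl stays hydrogen-bonded to the carbonyl group, and this free oxygen is the one that must become O1 for the prenyl group to end at C8.

Step 3
Reactants: 4 1-[2-hydroxy-3-(3-methylbut-2-enyl)-4,6-bis(triisopropylsilyloxy)phenyl]ethanone
Product: 6 8-(3-methylbut-2-enyl)-5,7-bis(triisopropylsilyloxy)chromen-4-one, via enaminone 5 (not isolated)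
Conditions: Me2NCH(OMe)2, PhMe, 95 °C; then AcOH, 80 °C
Reagents that add atoms: N,N-dimethylformamide dimethyl acetal, COC(OC)N(C)C
Why: Enaminone formation from the methyl ketone and the amide acetal followed by acid-promoted addition–elimination (oxa-Michael addition of the single free hydroxyl, loss of dimethylamine), a standard route to 2,3-unsubstituted chromones that aryl triisopropylsilyl ethers and the prenyl group tolerate.

Step 4
Reactants: 7 4-bromoresorcinol; 8 3-chloro-3-methylbut-1-yne
Product: 9 2-bromo-5-(2-methylbut-3-yn-2-yloxy)phenol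
Conditions: CuCl2·2H2O (1 mol%), DBU, MeCN, −5 to 0 °C (7 in slight excess)
Reagents that add atoms: none
Why: Copper-catalysed propargylic etherification of a phenol (substitution through a copper allenylidene formed from the tertiary propargylic chloride), expected at the hydroxyl para to bromine because the hydroxyl next to bromine is more hindered and less nucleophilic toward the congested tertiary carbon, with limiting 8 holding back double etherification.

Step 5
Reactants: 9 2-bromo-5-(2-methylbut-3-yn-2-yloxy)phenol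
Product: 10 [2-bromo-5-(2-methylbut-3-yn-2-yloxy)phenoxy]triisopropylsilane
Conditions: i-Pr3SiCl, imidazole, DMF, rt
Reagents that add atoms: chlorotri(propan-2-yl)silane, CC(C)[Si](Cl)(C(C)C)C(C)C
Why: Silylation of the remaining hindered phenol (silyl ether formation), which installs the bulky group that later shields C3' and that withstands organolithium reagents, aqueous boronate and heat.

Step 6
Reactants: 10 [2-bromo-5-(2-methylbut-3-yn-2-yloxy)phenoxy]triisopropylsilane
Product: 12 {3-[4-bromo-3-(triisopropylsilyloxy)phenoxy]-3-methylbut-1-ynyl}trimethylsilane, via alkynylmagnesium bromide 11 (not isolated)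
Conditions: EtMgBr, THF, 0 °C to rt; then Me3SiCl, 0 °C to rt
Reagents that add atoms: chlorotrimethylsilane, C[Si](C)(C)Cl
Why: Deprotonation of the terminal alkyne by the Grignard reagent and C-silylation of the alkynylmagnesium bromide, which masks the acidic C–H that would quench the aryllithium of step 7 and insert into arylrhodium in step 8, while EtMgBr does not exchange with the aryl bromide.

Step 7
Reactants: 12 {3-[4-bromo-3-(triisopropylsilyloxy)phenoxy]-3-methylbut-1-ynyl}trimethylsilane
Product: 15 [4-(2-methyl-4-trimethylsilylbut-3-yn-2-yloxy)-2-(triisopropylsilyloxy)phenyl]boronic acid, via aryllithium 13 (not isolated), via lithium triisopropoxyborate 14 (not isolated)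
Conditions: B(Oi-Pr)3 (1.3 equiv), then n-BuLi (1.1 equiv), THF/PhMe, −78 °C; 1 M aq. HCl to pH 5, 0 °C
Reagents that add atoms: triisopropyl borate, CC(C)OB(OC(C)C)OC(C)C; water, O
Why: Bromine–lithium exchange with in situ capture by the borate ester and hydrolysis of the ate complex, where the low temperature and the trap already in the flask leave the ortho-lithio aryl silyl ether no time for O-to-C silyl migration.

Step 8
Reactants: 6 8-(3-methylbut-2-enyl)-5,7-bis(triisopropylsilyloxy)chromen-4-one; 15 [4-(2-methyl-4-trimethylsilylbut-3-yn-2-yloxy)-2-(triisopropylsilyloxy)phenyl]boronic acid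
Product: 16 (2S)-2-[4-(2-methyl-4-trimethylsilylbut-3-yn-2-yloxy)-2-(triisopropylsilyloxy)phenyl]-8-(3-methylbut-2-enyl)-5,7-bis(triisopropylsilyloxy)chroman-4-one
Conditions: [RhCl(C2H4)2]2 (2.5 mol%), (1S,4S)-2,5-diphenylbicyclo[2.2.2]octa-2,5-diene [(S,S)-Ph-bod*] (5.5 mol%), KOH (0.2 equiv), 15 (3 equiv), 1,4-dioxane/H2O 10:1, 40 °C
Reagents that add atoms: none
Why: Rhodium-catalysed asymmetric 1,4-addition of an arylboronic acid to a chromone (Hayashi–Miyaura type), in which the aryl group passes from boron to the diene-bound rhodium hydroxide, inserts across C2=C3 on the Re face of C2 selected by the C2-symmetric diene (catalyst control, giving 2S) and water protonates the rhodium enolate, while the silyl cap keeps the alkyne out of carbometalation and the excess boronic acid buffers the hydroxide.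

Step 9
Reactants: 16 (2S)-2-[4-(2-methyl-4-trimethylsilylbut-3-yn-2-yloxy)-2-(triisopropylsilyloxy)phenyl]-8-(3-methylbut-2-enyl)-5,7-bis(triisopropylsilyloxy)chroman-4-one
Product: 17 (2S)-2-[4-(2-methylbut-3-yn-2-yloxy)-2-(triisopropylsilyloxy)phenyl]-8-(3-methylbut-2-enyl)-5,7-bis(triisopropylsilyloxy)chroman-4-one
Conditions: AgNO3 (10 mol%), acetone/H2O/CH2Cl2, rt
Reagents that add atoms: none
Why: Silver-catalysed protodesilylation of an alkynyl trimethylsilane (through a silver acetylide that the aqueous medium protonates), a neutral reaction that leaves the aryl triisopropylsilyl ethers, the ketone and the base-sensitive C2 centre untouched.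

Step 10
Reactants: 17 (2S)-2-[4-(2-methylbut-3-yn-2-yloxy)-2-(triisopropylsilyloxy)phenyl]-8-(3-methylbut-2-enyl)-5,7-bis(triisopropylsilyloxy)chroman-4-one
Product: 21 (2S)-2-[2,2-dimethyl-7-(triisopropylsilyloxy)-2H-chromen-6-yl]-8-(3-methylbut-2-enyl)-5,7-bis(triisopropylsilyloxy)chroman-4-one, via allenyl dienone 18 (not isolated), via allenylphenol 19 (not isolated), via ortho-quinone methide 20 (not isolated)
Conditions: o-xylene (degassed), 140 °C, Ar
Reagents that add atoms: none
Why: The aryl propargyl ether undergoes a [3,3] sigmatropic shift (aromatic propargyl Claisen rearrangement) that bonds C5' to the alkyne terminus and gives the allenyl dienone 18; enolisation to the allenylphenol 19 and a 1,5-hydrogen shift from O4'–H to the central allene carbon then give the (Z)-vinyl ortho-quinone methide 20. The closest known reaction is the thermal conversion of 1,1-dimethylpropargyl ethers of 3-alkoxyphenols into 7-alkoxy-2,2-dimethyl-2H-chromenes. Ring D closes by a thermally allowed disrotatory oxa-6π electrocyclisation of the 1-oxatriene in 20, which re-forms the O4'–CMe2 bond and restores the aromaticity of ring B. No stereocentre is created, since the sp3 carbon at C5' of 18 is lost on enolisation, and C2 is left alone because the cascade needs neither acid nor base and never produces a 4'-phenoxide. The step needs migration to C5' and not to C3': C3' lies between O2' and O4' and is shielded by the triisopropylsilyl group on O2', which the C1' substituent pushes toward C3', and this adds to the inherent preference of 3-oxygenated aryl propargyl ethers for the position para to that oxygen.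

Step 11
Reactants: 21 (2S)-2-[2,2-dimethyl-7-(triisopropylsilyloxy)-2H-chromen-6-yl]-8-(3-methylbut-2-enyl)-5,7-bis(triisopropylsilyloxy)chroman-4-one
Product: 22 (2S)-5,7-dihydroxy-2-(7-hydroxy-2,2-dimethyl-2H-chromen-6-yl)-8-(3-methylbut-2-enyl)chroman-4-one
Conditions: Bu4NF (3.6 equiv), AcOH (4.5 equiv), THF, 0 °C to rt
Reagents that add atoms: none
Why: Fluoride cleavage of the three aryl silyl ethers (Si–O cleavage driven by Si–F bond formation), in which acetic acid protonates each phenoxide as it is released so that no 2'-phenoxide survives to open ring C through an ortho-quinone methide, and no acid is present that could hydrate the chromene, cyclise the prenyl group onto O7 or ionise the C2–O1 bond.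

**Compound list**

1 | 2,4,6-trihydroxyacetophenone | CC(=O)c1c(O)cc(O)cc1O | starting material
2 | 1-bromo-3-methylbut-2-ene | CC(C)=CCBr | starting material
3 | 1-[2,4,6-trihydroxy-3-(3-methylbut-2-enyl)phenyl]ethanone | CC(=O)c1c(O)cc(O)c(CC=C(C)C)c1O | intermediate
4 | 1-[2-hydroxy-3-(3-methylbut-2-enyl)-4,6-bis(triisopropylsilyloxy)phenyl]ethanone | CC(=O)c1c(O)c(CC=C(C)C)c(O[Si](C(C)C)(C(C)C)C(C)C)cc1O[Si](C(C)C)(C(C)C)C(C)C | intermediate
5 | (E)-3-(dimethylamino)-1-[2-hydroxy-3-(3-methylbut-2-enyl)-4,6-bis(triisopropylsilyloxy)phenyl]prop-2-en-1-one | CN(C)/C=C/C(=O)c1c(O)c(CC=C(C)C)c(O[Si](C(C)C)(C(C)C)C(C)C)cc1O[Si](C(C)C)(C(C)C)C(C)C | intermediate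
6 | 8-(3-methylbut-2-enyl)-5,7-bis(triisopropylsilyloxy)chromen-4-one | CC(C)=CCc1c(O[Si](C(C)C)(C(C)C)C(C)C)cc(O[Si](C(C)C)(C(C)C)C(C)C)c2c(=O)ccoc12 | intermediate
7 | 4-bromoresorcinol (4-bromobenzene-1,3-diol) | Oc1ccc(Br)c(O)c1 | starting material
8 | 3-chloro-3-methylbut-1-yne | CC(C)(Cl)C#C | starting material
9 | 2-bromo-5-(2-methylbut-3-yn-2-yloxy)phenol | Oc1cc(OC(C)(C)C#C)ccc1Br | intermediate
10 | [2-bromo-5-(2-methylbut-3-yn-2-yloxy)phenoxy]triisopropylsilane | CC(C)[Si](Oc1cc(OC(C)(C)C#C)ccc1Br)(C(C)C)C(C)C | intermediate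
11 | bromo{3-[4-bromo-3-(triisopropylsilyloxy)phenoxy]-3-methylbut-1-ynyl}magnesium | Br[Mg]C#CC(C)(C)Oc1ccc(Br)c(O[Si](C(C)C)(C(C)C)C(C)C)c1 | intermediate
12 | {3-[4-bromo-3-(triisopropylsilyloxy)phenoxy]-3-methylbut-1-ynyl}trimethylsilane | C[Si](C)(C)C#CC(C)(C)Oc1ccc(Br)c(O[Si](C(C)C)(C(C)C)C(C)C)c1 | intermediate
13 | [4-(2-methyl-4-trimethylsilylbut-3-yn-2-yloxy)-2-(triisopropylsilyloxy)phenyl]lithium | [Li]c1ccc(OC(C)(C)C#C[Si](C)(C)C)cc1O[Si](C(C)C)(C(C)C)C(C)C | intermediate
14 | lithium triisopropoxy[4-(2-methyl-4-trimethylsilylbut-3-yn-2-yloxy)-2-(triisopropylsilyloxy)phenyl]borate | [Li+].CC(C)O[B-](OC(C)C)(OC(C)C)c1ccc(OC(C)(C)C#C[Si](C)(C)C)cc1O[Si](C(C)C)(C(C)C)C(C)C | intermediate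
15 | [4-(2-methyl-4-trimethylsilylbut-3-yn-2-yloxy)-2-(triisopropylsilyloxy)phenyl]boronic acid | OB(O)c1ccc(OC(C)(C)C#C[Si](C)(C)C)cc1O[Si](C(C)C)(C(C)C)C(C)C | intermediate
16 | (2S)-2-[4-(2-methyl-4-trimethylsilylbut-3-yn-2-yloxy)-2-(triisopropylsilyloxy)phenyl]-8-(3-methylbut-2-enyl)-5,7-bis(triisopropylsilyloxy)chroman-4-one | CC(C)=CCc1c(O[Si](C(C)C)(C(C)C)C(C)C)cc(O[Si](C(C)C)(C(C)C)C(C)C)c2c1O[C@H](c1ccc(OC(C)(C)C#C[Si](C)(C)C)cc1O[Si](C(C)C)(C(C)C)C(C)C)CC2=O | intermediate
17 | (2S)-2-[4-(2-methylbut-3-yn-2-yloxy)-2-(triisopropylsilyloxy)phenyl]-8-(3-methylbut-2-enyl)-5,7-bis(triisopropylsilyloxy)chroman-4-one | CC(C)=CCc1c(O[Si](C(C)C)(C(C)C)C(C)C)cc(O[Si](C(C)C)(C(C)C)C(C)C)c2c1O[C@H](c1ccc(OC(C)(C)C#C)cc1O[Si](C(C)C)(C(C)C)C(C)C)CC2=O | intermediate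
18 | (2S)-2-[3-(3-methylbuta-1,2-dienyl)-4-oxo-6-(triisopropylsilyloxy)cyclohexa-1,5-dien-1-yl]-8-(3-methylbut-2-enyl)-5,7-bis(triisopropylsilyloxy)chroman-4-one (both epimers at the sp3 ring carbon) | CC(C)=CCc1c(O[Si](C(C)C)(C(C)C)C(C)C)cc(O[Si](C(C)C)(C(C)C)C(C)C)c2c1O[C@H](C1=CC(C=C=C(C)C)C(=O)C=C1O[Si](C(C)C)(C(C)C)C(C)C)CC2=O | intermediate
19 | (2S)-2-[4-hydroxy-5-(3-methylbuta-1,2-dienyl)-2-(triisopropylsilyloxy)phenyl]-8-(3-methylbut-2-enyl)-5,7-bis(triisopropylsilyloxy)chroman-4-one | CC(C)=CCc1c(O[Si](C(C)C)(C(C)C)C(C)C)cc(O[Si](C(C)C)(C(C)C)C(C)C)c2c1O[C@H](c1cc(C=C=C(C)C)c(O)cc1O[Si](C(C)C)(C(C)C)C(C)C)CC2=O | intermediate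
20 | (2S)-2-[(3Z)-3-(3-methylbut-2-enylidene)-4-oxo-6-(triisopropylsilyloxy)cyclohexa-1,5-dien-1-yl]-8-(3-methylbut-2-enyl)-5,7-bis(triisopropylsilyloxy)chroman-4-one | CC(C)=CCc1c(O[Si](C(C)C)(C(C)C)C(C)C)cc(O[Si](C(C)C)(C(C)C)C(C)C)c2c1O[C@H](C1=C/C(=C/C=C(C)C)C(=O)C=C1O[Si](C(C)C)(C(C)C)C(C)C)CC2=O | intermediate
21 | (2S)-2-[2,2-dimethyl-7-(triisopropylsilyloxy)-2H-chromen-6-yl]-8-(3-methylbut-2-enyl)-5,7-bis(triisopropylsilyloxy)chroman-4-one | CC(C)=CCc1c(O[Si](C(C)C)(C(C)C)C(C)C)cc(O[Si](C(C)C)(C(C)C)C(C)C)c2c1O[C@H](c1cc3c(cc1O[Si](C(C)C)(C(C)C)C(C)C)OC(C)(C)C=C3)CC2=O | intermediate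
22 | (2S)-5,7-dihydroxy-2-(7-hydroxy-2,2-dimethyl-2H-chromen-6-yl)-8-(3-methylbut-2-enyl)chroman-4-one | CC(C)=CCc1c(O)cc(O)c2c1O[C@H](c1cc3c(cc1O)OC(C)(C)C=C3)CC2=O | target

**Step count and risks**

Total steps: 11. Longest linear sequence: 8 steps (steps 4 to 11, from 4-bromoresorcinol 7).

Steps most likely to fail:

1. Step 8. Transmetalation and insertion of the aryl group that carries the bulky ortho silyloxy substituent may be slower than protodeboronation, or facial selection may be incomplete. The fallback makes the C2–C1' bond without an organometallic catalyst and sets out from 12 and 4.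
   - Bromine–lithium exchange of 12 (n-BuLi, THF, −78 °C) and quenching with DMF should give 4-(2-methyl-4-trimethylsilylbut-3-yn-2-yloxy)-2-(triisopropylsilyloxy)benzaldehyde F1.
   - Aldol addition of the dilithium salt of 4 (LiN(SiMe3)2, THF, −78 °C) to this aldehyde should give the racemic β-hydroxy ketone aldol adduct F2.
   - Warming with NaOAc in EtOH should dehydrate it to the (E)-chalcone F3, which under the same conditions closes by oxa-Michael addition to the racemic flavanone F4.
   - Preparative HPLC on a chiral stationary phase would then separate the 2S enantiomer, which is 16, where the route is rejoined.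

2. Step 10. Migration to C3' may compete with migration to C5', or the C2 configuration may erode through reversible opening of ring C during prolonged heating. The fallback moves the annulation ahead of the asymmetric step, so that neither a regioisomer nor heat reaches the flavanone, and sets out from 10.
   - Heating 10 in o-xylene at 140 °C should give 6-bromo-2,2-dimethyl-7-(triisopropylsilyloxy)-2H-chromene F5, with any angular isomer removed at this inexpensive stage.
   - Bromine–lithium exchange with B(Oi-Pr)3 present (n-BuLi, −78 °C) and hydrolysis should give [2,2-dimethyl-7-(triisopropylsilyloxy)-2H-chromen-6-yl]boronic acid F6.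
   - Its rhodium-catalysed addition to chromone 6 under the conditions of step 8 leads directly to 21, where the route is rejoined.

3. Step 4. Etherification may also take place at the hydroxyl next to bromine, or at both hydroxyls, so that the wanted mono-ether is formed unselectively. The fallback tells the two hydroxyls apart with a temporary acyl group and sets out from 7.
   - Pivaloyl chloride and pyridine in CH2Cl2 at −20 °C should acylate the unhindered hydroxyl to give 4-bromo-3-hydroxyphenyl 2,2-dimethylpropanoate F7.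
   - i-Pr3SiCl and imidazole in DMF should then give 4-bromo-3-(triisopropylsilyloxy)phenyl 2,2-dimethylpropanoate F8.
   - Reductive removal of the pivalate with i-Bu2AlH in CH2Cl2 at −78 °C should give 4-bromo-3-(triisopropylsilyloxy)phenol F9.
   - Copper-catalysed etherification of this phenol with 8 (CuCl2·2H2O, DBU, MeCN, 0 °C) gives 10, where the route is rejoined.

**Further compounds**

F1 | step 8 | 4-(2-methyl-4-trimethylsilylbut-3-yn-2-yloxy)-2-(triisopropylsilyloxy)benzaldehyde | O=Cc1ccc(OC(C)(C)C#C[Si](C)(C)C)cc1O[Si](C(C)C)(C(C)C)C(C)C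
F2 | step 8 | rac-3-hydroxy-1-[2-hydroxy-3-(3-methylbut-2-enyl)-4,6-bis(triisopropylsilyloxy)phenyl]-3-[4-(2-methyl-4-trimethylsilylbut-3-yn-2-yloxy)-2-(triisopropylsilyloxy)phenyl]propan-1-one | CC(C)=CCc1c(O)c(C(=O)CC(O)c2ccc(OC(C)(C)C#C[Si](C)(C)C)cc2O[Si](C(C)C)(C(C)C)C(C)C)c(O[Si](C(C)C)(C(C)C)C(C)C)cc1O[Si](C(C)C)(C(C)C)C(C)C
F3 | step 8 | (E)-1-[2-hydroxy-3-(3-methylbut-2-enyl)-4,6-bis(triisopropylsilyloxy)phenyl]-3-[4-(2-methyl-4-trimethylsilylbut-3-yn-2-yloxy)-2-(triisopropylsilyloxy)phenyl]prop-2-en-1-one | CC(C)=CCc1c(O)c(C(=O)/C=C/c2ccc(OC(C)(C)C#C[Si](C)(C)C)cc2O[Si](C(C)C)(C(C)C)C(C)C)c(O[Si](C(C)C)(C(C)C)C(C)C)cc1O[Si](C(C)C)(C(C)C)C(C)C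
F4 | step 8 | rac-2-[4-(2-methyl-4-trimethylsilylbut-3-yn-2-yloxy)-2-(triisopropylsilyloxy)phenyl]-8-(3-methylbut-2-enyl)-5,7-bis(triisopropylsilyloxy)chroman-4-one | CC(C)=CCc1c(O[Si](C(C)C)(C(C)C)C(C)C)cc(O[Si](C(C)C)(C(C)C)C(C)C)c2c1OC(c1ccc(OC(C)(C)C#C[Si](C)(C)C)cc1O[Si](C(C)C)(C(C)C)C(C)C)CC2=O
F5 | step 10 | 6-bromo-2,2-dimethyl-7-(triisopropylsilyloxy)-2H-chromene | CC1(C)C=Cc2cc(Br)c(O[Si](C(C)C)(C(C)C)C(C)C)cc2O1
F6 | step 10 | [2,2-dimethyl-7-(triisopropylsilyloxy)-2H-chromen-6-yl]boronic acid | CC1(C)C=Cc2cc(B(O)O)c(O[Si](C(C)C)(C(C)C)C(C)C)cc2O1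
F7 | step 4 | 4-bromo-3-hydroxyphenyl 2,2-dimethylpropanoate | CC(C)(C)C(=O)Oc1ccc(Br)c(O)c1
F8 | step 4 | 4-bromo-3-(triisopropylsilyloxy)phenyl 2,2-dimethylpropanoate | CC(C)(C)C(=O)Oc1ccc(Br)c(O[Si](C(C)C)(C(C)C)C(C)C)c1
F9 | step 4 | 4-bromo-3-(triisopropylsilyloxy)phenol | Oc1ccc(Br)c(O[Si](C(C)C)(C(C)C)C(C)C)c1
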